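**Plan**

- Cuts: the oxolane is opened at O1–C5 and C3–C4 in one formal [3+2] step, giving an α-silyloxy aldehyde (O1–C2–C3) and an (E)-cinnamyl alkene (C4=C5). Before that: the dihydrobenzofuran C2'–C3' bond (carbenoid C–H insertion), the aryl–C3' bond, the side-chain C=C and the benzylic ether O–C bond.
- Forward order: aldehyde 6 in three steps; the dihydrobenzofuran ring is closed first (step 7), the oxolane ring second (step 10); then desilylation and debenzylation.
- Stereochemistry: oxolane C2 comes from methyl (S)-glycidate; C3, C4 and C5 follow from C2 in the chelate-controlled annulation; C2'/C3' (cis, kinetic) come from a chiral dirhodium carboxylate.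
- Enabling feature: oxolane C5 is benzylic to the benzene ring of the dihydrobenzofuran and para to its ring oxygen O1', so a cation at C5 is a stabilised quinone-methide-type oxocarbenium, as in lignan biosynthesis. O1–C2–C3(OH) is the 1,2-dioxygen pattern of an α-oxy aldehyde.
- Numbering used: oxolane O1, C2 (arylmethyl), C3 (OH), C4 (CH2OH), C5 (aryl); dihydrobenzofuran O1', C2' (aryl), C3' (CH2OH), C5' (bonded to oxolane C5), C7' (OMe). In the target the oxolane is 2,3-cis, 3,4-trans, 4,5-trans (all S) and the dihydrobenzofuran is 2',3'-cis (2'R,3'R).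

Key step: step 10

Assumption: the sense of induction of Rh2(S-PTTL)4 in step 7 (2'R series) is taken by analogy with related cis-2-aryl-2,3-dihydrobenzofuran-3-carboxylates; should the opposite sense result, Rh2(R-PTTL)4 is used with nothing else changed.

Abbreviation: DBF = (2R,3R)-2-[4-(benzyloxy)-3-methoxyphenyl]-7-methoxy-3-{[(triisopropylsilyl)oxy]methyl}-2,3-dihydro-1-benzofuran-5-yl.

**Route**

Step 1
Reactants: 1 1-(benzyloxy)-4-bromo-2-methoxybenzene; 2 methyl (S)-glycidate
Product: 4 methyl (2S)-3-[4-(benzyloxy)-3-methoxyphenyl]-2-hydroxypropanoate, via aryl Grignard reagent 3 (not isolated)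
Conditions: Mg, THF, 40 °C; then added to 2, CuBr·SMe2 (10 mol%), THF, −40 to −20 °C; aq. NH4Cl
Reagents that add atoms: none
Why: Copper-catalysed Grignard opening of the glycidic ester (SN2 at the unsubstituted epoxide carbon, faster than ester addition at low temperature) leaves the stereocentre of 2 untouched, so its (S) configuration becomes oxolane C2.

Step 2
Reactants: 4 methyl (2S)-3-[4-(benzyloxy)-3-methoxyphenyl]-2-hydroxypropanoate
Product: 5 methyl (2S)-3-[4-(benzyloxy)-3-methoxyphenyl]-2-[(triethylsilyl)oxy]propanoate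
Conditions: Et3SiCl, imidazole, DMF, 0 °C
Reagents that add atoms: chlorotriethylsilane, CC[Si](Cl)(CC)CC
Why: Standard silylation of a secondary alcohol; the small triethylsilyl group is chosen because it still allows chelation and is lost easily in step 10.

Step 3
Reactants: 5 methyl (2S)-3-[4-(benzyloxy)-3-methoxyphenyl]-2-[(triethylsilyl)oxy]propanoate
Product: 6 (2S)-3-[4-(benzyloxy)-3-methoxyphenyl]-2-[(triethylsilyl)oxy]propanal
Conditions: i-Bu2AlH (1.1 equiv), CH2Cl2, −78 °C; MeOH, then aq. potassium sodium tartrate; used crude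
Reagents that add atoms: none
Why: Half-reduction of an α-silyloxy ester stops at the aldehyde because the tetrahedral aluminium hemiacetal is stable at −78 °C, and immediate use avoids α-epimerisation.

Step 4
Reactants: 7 5-iodovanillin; 8 [4-(benzyloxy)-3-methoxyphenyl]methanol
Product: 9 4-{[4-(benzyloxy)-3-methoxyphenyl]methoxy}-3-iodo-5-methoxybenzaldehyde
Conditions: PPh3, DIAD, THF, 0 °C to rt
Reagents that add atoms: none
Why: Mitsunobu etherification should work because the phenol is acidified by the para formyl group and the alcohol is primary and benzylic.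

Step 5
Reactants: 9 4-{[4-(benzyloxy)-3-methoxyphenyl]methoxy}-3-iodo-5-methoxybenzaldehyde; 10 triethyl phosphonoacetate
Product: 11 ethyl (E)-3-(4-{[4-(benzyloxy)-3-methoxyphenyl]methoxy}-3-iodo-5-methoxyphenyl)prop-2-enoate
Conditions: LiCl, DBU, MeCN, rt
Reagents that add atoms: none
Why: Horner–Wadsworth–Emmons olefination under Masamune–Roush conditions should give the (E)-cinnamate through the thermodynamically favoured anti elimination pathway.

Step 6
Reactants: 11 ethyl (E)-3-(4-{[4-(benzyloxy)-3-methoxyphenyl]methoxy}-3-iodo-5-methoxyphenyl)prop-2-enoate; 12 ethyl diazoacetate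
Product: 13 ethyl 2-diazo-2-{2-{[4-(benzyloxy)-3-methoxyphenyl]methoxy}-5-[(E)-3-ethoxy-3-oxoprop-1-enyl]-3-methoxyphenyl}acetate
Conditions: Pd(PPh3)4 (5 mol%), Ag2CO3 (0.5 equiv), Et3N (1.3 equiv), toluene, rt
Reagents that add atoms: none
Why: Palladium-catalysed cross-coupling of an aryl iodide with the C–H bond of a diazoacetate (oxidative addition to zerovalent palladium, silver-assisted transfer of the diazoacetate carbon, reductive elimination) keeps the diazo group at room temperature, and the disubstituted cinnamate is a poor Heck or dipolarophile partner.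

Step 7
Reactants: 13 ethyl 2-diazo-2-{2-{[4-(benzyloxy)-3-methoxyphenyl]methoxy}-5-[(E)-3-ethoxy-3-oxoprop-1-enyl]-3-methoxyphenyl}acetate
Product: 14 ethyl (2R,3S)-2-[4-(benzyloxy)-3-methoxyphenyl]-5-[(E)-3-ethoxy-3-oxoprop-1-enyl]-7-methoxy-2,3-dihydro-1-benzofuran-3-carboxylate (2,3-cis)
Conditions: Rh2(S-PTTL)4 (dirhodium tetrakis[N-phthaloyl-(S)-tert-leucinate], 1 mol%), toluene, −60 °C
Reagents that add atoms: none
Why: Intramolecular rhodium-carbenoid 1,5 C–H insertion into the doubly activated ArCH2–O methylene closes the five-membered ring, gives the cis ester as the kinetic product, and sets both stereocentres through the chiral carboxylate ligands; intermolecular attack on the electron-poor cinnamate should not compete.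

Step 8
Reactants: 14 ethyl (2R,3S)-2-[4-(benzyloxy)-3-methoxyphenyl]-5-[(E)-3-ethoxy-3-oxoprop-1-enyl]-7-methoxy-2,3-dihydro-1-benzofuran-3-carboxylate
Product: 15 (E)-3-{(2R,3R)-2-[4-(benzyloxy)-3-methoxyphenyl]-3-(hydroxymethyl)-7-methoxy-2,3-dihydro-1-benzofuran-5-yl}prop-2-en-1-ol (2,3-cis)
Conditions: i-Bu2AlH (5 equiv), CH2Cl2, −78 °C; aq. potassium sodium tartrate
Reagents that add atoms: none
Why: The non-basic hydride reduces both esters by 1,2-addition (cinnamate to allylic alcohol) without enolising C3', so the cis relationship should be kept.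

Step 9
Reactants: 15 (E)-3-{(2R,3R)-2-[4-(benzyloxy)-3-methoxyphenyl]-3-(hydroxymethyl)-7-methoxy-2,3-dihydro-1-benzofuran-5-yl}prop-2-en-1-ol
Product: 16 (2R,3R)-2-[4-(benzyloxy)-3-methoxyphenyl]-7-methoxy-3-{[(triisopropylsilyl)oxy]methyl}-5-{(E)-3-[(triisopropylsilyl)oxy]prop-1-enyl}-2,3-dihydro-1-benzofuran
Conditions: i-Pr3SiCl (2.5 equiv), imidazole, DMF, rt
Reagents that add atoms: chlorotriisopropylsilane, CC(C)[Si](Cl)(C(C)C)C(C)C
Why: Standard silylation of two primary alcohols; the bulky, weakly Lewis-basic triisopropylsilyl ethers are chosen to resist coordination by SnCl4 and allylic ionisation in step 10.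

Step 10
Reactants: 6 (2S)-3-[4-(benzyloxy)-3-methoxyphenyl]-2-[(triethylsilyl)oxy]propanal; 16 (2R,3R)-2-[4-(benzyloxy)-3-methoxyphenyl]-7-methoxy-3-{[(triisopropylsilyl)oxy]methyl}-5-{(E)-3-[(triisopropylsilyl)oxy]prop-1-enyl}-2,3-dihydro-1-benzofuran
Product: 18 (2S,3S,4S,5S)-2-[4-(benzyloxy)-3-methoxybenzyl]-5-DBF-4-{[(triisopropylsilyl)oxy]methyl}oxolan-3-ol, via stannate-bound benzylic cation 17 (not isolated)
Conditions: 6 (1.3 equiv) pre-complexed with SnCl4 (1.3 equiv), 2,6-di-tert-butyl-4-methylpyridine (0.3 equiv), CH2Cl2, −78 °C; then 16, −78 °C; aq. NaHCO3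
Reagents that add atoms: none
Why: SnCl4 binds the aldehyde oxygen and the small α-triethylsilyloxy oxygen of 6 in a five-membered chelate, the electron-rich (E)-alkene of 16 attacks the carbonyl carbon through its CH2OSi-bearing carbon from the chelate face opposite the arylmethyl group, and the resulting benzylic cation 17, a quinone-methide-type oxocarbenium stabilised by the para ring oxygen O1', is captured by the silyl ether oxygen with loss of Et3SiCl. The closest known reaction type is the Lewis-acid-mediated formal [3+2] annulation of α-silyloxy aldehydes with styrenes or allylsilanes to tetrahydrofuran-3-ols (Prins-type addition followed by cation capture). The oxolane closes by 5-exo-trig attack of O1 on cationic C5, the C5=C(ipso) bond of the quinoid form lying outside the new ring. C3 is set by Cram-chelate control from C2 (arylmethyl and OH cis), C4 by the open antiperiplanar transition state that places its hydrogen between the two chelate arms, as in chelation-controlled Mukaiyama aldol additions (syn,syn triad, hence 3,4-trans), and C5 by ring closure with the aryl group trans to the C4 substituent, which also matches suprafacial use of the (E)-alkene. The step needs chelate over Felkin–Anh facial selectivity, secured by the bidentate Lewis acid and the small silyl group, and reaction at the alkene without ionising the allylic silyl ether or the cis-dihydrobenzofuran C2'–O1' bond, secured by pre-complexing SnCl4 with an equimolar amount of 6 at −78 °C, the bulky silyl ethers and the hindered pyridine buffer.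

Step 11
Reactants: 18 (2S,3S,4S,5S)-2-[4-(benzyloxy)-3-methoxybenzyl]-5-DBF-4-{[(triisopropylsilyl)oxy]methyl}oxolan-3-ol
Product: 19 (2S,3S,4S,5S)-2-[4-(benzyloxy)-3-methoxybenzyl]-5-{(2R,3R)-2-[4-(benzyloxy)-3-methoxyphenyl]-3-(hydroxymethyl)-7-methoxy-2,3-dihydro-1-benzofuran-5-yl}-4-(hydroxymethyl)oxolan-3-ol
Conditions: Bu4NF (3 equiv), THF, 0 °C to rt
Reagents that add atoms: none
Why: Fluoride cleaves both primary silyl ethers while the phenols stay benzylated, so no phenoxide is formed that could open the cis-dihydrobenzofuran through a quinone methide.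

Step 12
Reactants: 19 (2S,3S,4S,5S)-2-[4-(benzyloxy)-3-methoxybenzyl]-5-{(2R,3R)-2-[4-(benzyloxy)-3-methoxyphenyl]-3-(hydroxymethyl)-7-methoxy-2,3-dihydro-1-benzofuran-5-yl}-4-(hydroxymethyl)oxolan-3-ol
Product: 20 (2S,3S,4S,5S)-2-(4-hydroxy-3-methoxybenzyl)-5-[(2R,3R)-2-(4-hydroxy-3-methoxyphenyl)-3-(hydroxymethyl)-7-methoxy-2,3-dihydro-1-benzofuran-5-yl]-4-(hydroxymethyl)oxolan-3-ol (CNP0179668.1)
Conditions: H2 (1 atm), Pd/C (10 wt%), EtOAc–EtOH, rt, stopped at full debenzylation
Reagents that add atoms: none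
Why: Hydrogenolysis of the two aryl benzyl ethers under neutral conditions should be much faster than cleavage of the cyclic benzylic C–O bonds of the oxolane and the dihydrobenzofuran, and no stereocentre is touched.

**Compound list**

1 | 1-(benzyloxy)-4-bromo-2-methoxybenzene | COc1cc(Br)ccc1OCc1ccccc1 | starting material
2 | methyl (2S)-oxirane-2-carboxylate (methyl (S)-glycidate) | COC(=O)[C@@H]1CO1 | starting material
3 | [4-(benzyloxy)-3-methoxyphenyl]magnesium bromide | COc1cc([Mg]Br)ccc1OCc1ccccc1 | intermediate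
4 | methyl (2S)-3-[4-(benzyloxy)-3-methoxyphenyl]-2-hydroxypropanoate | COC(=O)[C@@H](O)Cc1ccc(OCc2ccccc2)c(OC)c1 | intermediate
5 | methyl (2S)-3-[4-(benzyloxy)-3-methoxyphenyl]-2-[(triethylsilyl)oxy]propanoate | COC(=O)[C@@H](O[Si](CC)(CC)CC)Cc1ccc(OCc2ccccc2)c(OC)c1 | intermediate
6 | (2S)-3-[4-(benzyloxy)-3-methoxyphenyl]-2-[(triethylsilyl)oxy]propanal | O=C[C@@H](O[Si](CC)(CC)CC)Cc1ccc(OCc2ccccc2)c(OC)c1 | intermediate
7 | 5-iodovanillin (4-hydroxy-3-iodo-5-methoxybenzaldehyde) | COc1cc(C=O)cc(I)c1O | starting material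
8 | [4-(benzyloxy)-3-methoxyphenyl]methanol | COc1cc(CO)ccc1OCc1ccccc1 | starting material
9 | 4-{[4-(benzyloxy)-3-methoxyphenyl]methoxy}-3-iodo-5-methoxybenzaldehyde | COc1cc(C=O)cc(I)c1OCc1ccc(OCc2ccccc2)c(OC)c1 | intermediate
10 | triethyl phosphonoacetate | CCOC(=O)CP(=O)(OCC)OCC | starting material
11 | ethyl (E)-3-(4-{[4-(benzyloxy)-3-methoxyphenyl]methoxy}-3-iodo-5-methoxyphenyl)prop-2-enoate | CCOC(=O)/C=C/c1cc(I)c(OCc2ccc(OCc3ccccc3)c(OC)c2)c(OC)c1 | intermediate
12 | ethyl diazoacetate | CCOC(=O)C=[N+]=[N-] | starting material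
13 | ethyl 2-diazo-2-{2-{[4-(benzyloxy)-3-methoxyphenyl]methoxy}-5-[(E)-3-ethoxy-3-oxoprop-1-enyl]-3-methoxyphenyl}acetate | CCOC(=O)C(=[N+]=[N-])c1cc(/C=C/C(=O)OCC)cc(OC)c1OCc1ccc(OCc2ccccc2)c(OC)c1 | intermediate
14 | ethyl (2R,3S)-2-[4-(benzyloxy)-3-methoxyphenyl]-5-[(E)-3-ethoxy-3-oxoprop-1-enyl]-7-methoxy-2,3-dihydro-1-benzofuran-3-carboxylate (2,3-cis) | CCOC(=O)/C=C/c1cc(OC)c2c(c1)[C@H](C(=O)OCC)[C@H](c1ccc(OCc3ccccc3)c(OC)c1)O2 | intermediate
15 | (E)-3-{(2R,3R)-2-[4-(benzyloxy)-3-methoxyphenyl]-3-(hydroxymethyl)-7-methoxy-2,3-dihydro-1-benzofuran-5-yl}prop-2-en-1-ol (2,3-cis) | OC/C=C/c1cc(OC)c2c(c1)[C@H](CO)[C@H](c1ccc(OCc3ccccc3)c(OC)c1)O2 | intermediate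
16 | (2R,3R)-2-[4-(benzyloxy)-3-methoxyphenyl]-7-methoxy-3-{[(triisopropylsilyl)oxy]methyl}-5-{(E)-3-[(triisopropylsilyl)oxy]prop-1-enyl}-2,3-dihydro-1-benzofuran | CC(C)[Si](OC/C=C/c1cc(OC)c2c(c1)[C@H](CO[Si](C(C)C)(C(C)C)C(C)C)[C@H](c1ccc(OCc3ccccc3)c(OC)c1)O2)(C(C)C)C(C)C | intermediate
17 | open-chain zwitterion: cation at the DBF-bearing benzylic carbon, tetrachlorostannate alkoxide at the carbinol carbon, triethylsilyl ether still on the oxygen that becomes O1 | COc1cc(C[C@H](O[Si](CC)(CC)CC)[C@@H](O[Sn-](Cl)(Cl)(Cl)Cl)[C@H](CO[Si](C(C)C)(C(C)C)C(C)C)[CH+]c3cc(OC)c4c(c3)[C@H](CO[Si](C(C)C)(C(C)C)C(C)C)[C@H](c3ccc(OCc5ccccc5)c(OC)c3)O4)ccc1OCc1ccccc1 | intermediate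
18 | (2S,3S,4S,5S)-2-[4-(benzyloxy)-3-methoxybenzyl]-5-DBF-4-{[(triisopropylsilyl)oxy]methyl}oxolan-3-ol | COc1cc(C[C@@H]2O[C@H](c3cc(OC)c4c(c3)[C@H](CO[Si](C(C)C)(C(C)C)C(C)C)[C@H](c3ccc(OCc5ccccc5)c(OC)c3)O4)[C@@H](CO[Si](C(C)C)(C(C)C)C(C)C)[C@@H]2O)ccc1OCc1ccccc1 | intermediate
19 | (2S,3S,4S,5S)-2-[4-(benzyloxy)-3-methoxybenzyl]-5-{(2R,3R)-2-[4-(benzyloxy)-3-methoxyphenyl]-3-(hydroxymethyl)-7-methoxy-2,3-dihydro-1-benzofuran-5-yl}-4-(hydroxymethyl)oxolan-3-ol | COc1cc(C[C@@H]2O[C@H](c3cc(OC)c4c(c3)[C@H](CO)[C@H](c3ccc(OCc5ccccc5)c(OC)c3)O4)[C@@H](CO)[C@@H]2O)ccc1OCc1ccccc1 | intermediate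
20 | (2S,3S,4S,5S)-2-(4-hydroxy-3-methoxybenzyl)-5-[(2R,3R)-2-(4-hydroxy-3-methoxyphenyl)-3-(hydroxymethyl)-7-methoxy-2,3-dihydro-1-benzofuran-5-yl]-4-(hydroxymethyl)oxolan-3-ol | COc1cc(C[C@@H]2O[C@H](c3cc(OC)c4c(c3)[C@H](CO)[C@H](c3ccc(O)c(OC)c3)O4)[C@@H](CO)[C@@H]2O)ccc1O | target

**Totals and risks**

Total step count: 12. Longest linear sequence: 9 steps (steps 4 to 12, from 7 and 8); the aldehyde branch (steps 1 to 3) joins at step 10.

Steps most likely to fail:

Step 10. The chelate may not hold, so that Felkin–Anh attack gives the wrong face at C3 and with it the wrong C4 and C5. The Lewis acid may also ionise the allylic silyl ether or the C2'–O1' benzylic bond (cis-to-trans epimerisation of the dihydrobenzofuran), or the electron-rich alkene may oligomerise. The fallback makes the two bonds in separate, known operations; it sets out from 16 and 6 and comes back at 18. Tsuji–Wacker oxidation of 16 (PdCl2, CuCl, O2, DMF–H2O) should place the carbonyl at the benzylic carbon, distal to the allylic silyloxy group, to give the aryl ketone F1. Silylation (Me3SiOTf, Et3N, CH2Cl2, 0 °C) should give the (Z)-trimethylsilyl enol ether F2. A Mukaiyama aldol addition of F2 to 6 under Me2AlCl chelation (CH2Cl2, −78 °C), a Lewis acid that chelates α-silyloxy aldehydes, should give the syn,syn β-hydroxy ketone F3. NaBH4 (MeOH, 0 °C) should then give the benzylic alcohol F4 as a mixture of carbinol epimers, which does not matter. BF3·OEt2 (CH2Cl2, −78 °C) ionises this benzylic alcohol to the same type of cation as 17; the silyl ether oxygen captures it with the aryl group trans to the C4 substituent and gives 18.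

Step 7. Enantio- or cis-selectivity may be eroded by the methoxy group next to the ether oxygen or by the ethyl ester, and carbene dimerisation may compete. The fallback replaces catalyst control by classical resolution; it sets out from 15 of insufficient enantiomeric purity (made through steps 7 and 8 as written) and comes back at enantiopure 15. Both hydroxyl groups are esterified with (R)-2-methoxy-2-phenylacetic acid (EDC, catalytic DMAP, CH2Cl2, 0 °C) to give the bis[(R)-O-methylmandelate] F5. The diastereomers are separated by chromatography or crystallisation, and K2CO3 in MeOH returns 15. Any residual minor enantiomer of 16 would in addition give a diastereomer of 18 in step 10, removable there.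

Step 6. The coupling may be sluggish next to the ortho benzylic ether, and the diazo group may be lost on palladium (carbene and azine formation). The fallback builds the diazo ester by arylation and diazo transfer; it sets out from 11 and comes back at 13. Copper-catalysed arylation of diethyl malonate with 11 (CuI, 2-picolinic acid, Cs2CO3, dioxane, 40 °C) should give the aryl malonate F6. Krapcho dealkoxycarbonylation (LiCl, wet DMSO, 130 °C; the cinnamate ester is not activated and should survive) should give the aryl acetate F7. Regitz diazo transfer (4-acetamidobenzenesulfonyl azide, DBU, MeCN, 0 °C to rt) then gives 13.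

**Further compounds**

F1 | step 10 | 1-DBF-3-[(triisopropylsilyl)oxy]propan-1-one | CC(C)[Si](OCCC(=O)c1cc(OC)c2c(c1)[C@H](CO[Si](C(C)C)(C(C)C)C(C)C)[C@H](c1ccc(OCc3ccccc3)c(OC)c1)O2)(C(C)C)C(C)C
F2 | step 10 | (Z)-1-DBF-3-[(triisopropylsilyl)oxy]-1-[(trimethylsilyl)oxy]prop-1-ene | C[Si](C)(C)O/C(=C\CO[Si](C(C)C)(C(C)C)C(C)C)c1cc(OC)c2c(c1)[C@H](CO[Si](C(C)C)(C(C)C)C(C)C)[C@H](c1ccc(OCc3ccccc3)c(OC)c1)O2
F3 | step 10 | (2S,3S,4S)-5-[4-(benzyloxy)-3-methoxyphenyl]-1-DBF-3-hydroxy-4-[(triethylsilyl)oxy]-2-{[(triisopropylsilyl)oxy]methyl}pentan-1-one (syn,syn) | COc1cc(C[C@H](O[Si](CC)(CC)CC)[C@@H](O)[C@H](CO[Si](C(C)C)(C(C)C)C(C)C)C(=O)c3cc(OC)c4c(c3)[C@H](CO[Si](C(C)C)(C(C)C)C(C)C)[C@H](c3ccc(OCc5ccccc5)c(OC)c3)O4)ccc1OCc1ccccc1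
F4 | step 10 | 1,3-diol from reduction of the ketone of F3, both epimers at the new benzylic carbinol, other centres as in F3 | COc1cc(C[C@H](O[Si](CC)(CC)CC)[C@@H](O)[C@H](CO[Si](C(C)C)(C(C)C)C(C)C)C(O)c3cc(OC)c4c(c3)[C@H](CO[Si](C(C)C)(C(C)C)C(C)C)[C@H](c3ccc(OCc5ccccc5)c(OC)c3)O4)ccc1OCc1ccccc1
F5 | step 7 | bis[(2R)-2-methoxy-2-phenylacetate] of 15 | CO[C@H](c1ccccc1)C(=O)OC/C=C/c1cc(OC)c2c(c1)[C@H](COC(=O)[C@H](OC)c1ccccc1)[C@H](c1ccc(OCc3ccccc3)c(OC)c1)O2
F6 | step 6 | diethyl 2-{2-{[4-(benzyloxy)-3-methoxyphenyl]methoxy}-5-[(E)-3-ethoxy-3-oxoprop-1-enyl]-3-methoxyphenyl}propanedioate | CCOC(=O)C(C(=O)OCC)c1cc(/C=C/C(=O)OCC)cc(OC)c1OCc1ccc(OCc2ccccc2)c(OC)c1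
F7 | step 6 | ethyl (E)-3-{4-{[4-(benzyloxy)-3-methoxyphenyl]methoxy}-3-(2-ethoxy-2-oxoethyl)-5-methoxyphenyl}prop-2-enoate | CCOC(=O)Cc1cc(/C=C/C(=O)OCC)cc(OC)c1OCc1ccc(OCc2ccccc2)c(OC)c1
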